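## Retrosynthetic overview

1. Target numbering used throughout: C1 (OAc), C2=C3 (C3 carries C7H2OBz), C4 (OH), C5 (OBz), C6 (OH). The last C–C bond made is C3–C4: an intramolecular Ni/Cr (Nozaki–Hiyama–Kishi) addition of a (Z)-alkenyl iodide (C3) to an aldehyde (C4) closes the cyclohexene on a chain that already carries all three esters. One desilylation then gives the target.
2. Enabling feature: C2=C3(C7)–C4(OH) is a 2-substituted cyclohex-2-en-1-ol, the retron of an alkenyl-metal/aldehyde addition. The ring carbons C2, C1, C6, C5, C4 are C1 to C5 of D-arabinose, with C1/C6/C5 bearing the oxygens of sugar C2/C3/C4.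
3. The ester pattern needs no ester-selective step. The Wittig ring opening frees the furanose ring oxygen, which is benzoylated together with the new primary C7 hydroxyl. One di-tert-butylsilylene masks O3/O5 of the sugar and is later opened at the primary oxygen only.
4. Ring order: the lactone/furanose ring and the six-membered silylene are temporary rings, opened in steps 4 and 9. The only ring of the target, the carbocycle, is formed last (step 11).

Key step: step 11

Remark: D-arabinono-1,4-lactone is taken as a commercial starting material (it is the bromine-water oxidation product of D-arabinose). Lactol 4 is used as its anomeric mixture, because the anomeric centre is destroyed in step 4.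

## Route

Step 1
Reactants: 1 D-arabinono-1,4-lactone
Product: 2 3,5-O-(di-tert-butylsilanediyl)-D-arabinono-1,4-lactone
Conditions: tBu2Si(OTf)2, pyridine, DMF, −40 → 0 °C
Reagents that add atoms: di-tert-butylsilyl bis(trifluoromethanesulfonate) `CC(C)(C)[Si](OS(=O)(=O)C(F)(F)F)(OS(=O)(=O)C(F)(F)F)C(C)(C)C`
Why: Silylene formation: the bis-triflate should silylate the primary O5 first and then close onto O3 to a six-membered 1,3-dioxa-2-silinane, leaving the 2-hydroxyl free; no stereocentre is touched.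

Step 2
Reactants: 2 3,5-O-(di-tert-butylsilanediyl)-D-arabinono-1,4-lactone
Product: 3 3,5-O-(di-tert-butylsilanediyl)-2-O-(triethylsilyl)-D-arabinono-1,4-lactone
Conditions: Et3SiCl, imidazole, DMF, 0 °C → rt
Reagents that add atoms: chlorotriethylsilane `CC[Si](Cl)(CC)CC`
Why: Standard silyl ether formation at the only free hydroxyl; triethylsilyl is chosen because it survives hydride reductions and can later be removed beside the silylene and exchanged for the acetate.

Step 3
Reactants: 3 3,5-O-(di-tert-butylsilanediyl)-2-O-(triethylsilyl)-D-arabinono-1,4-lactone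
Product: 4 3,5-O-(di-tert-butylsilanediyl)-2-O-(triethylsilyl)-D-arabinofuranose (α/β lactol)
Conditions: iBu2AlH (1.1 equiv), CH2Cl2, −78 °C; Rochelle salt work-up
Reagents that add atoms: none
Why: Half-reduction of a γ-lactone to the lactol by iBu2AlH, whose tetrahedral aluminate is stable at −78 °C; the silyl groups are inert and the new anomeric centre is irrelevant.

Step 4
Reactants: 4 3,5-O-(di-tert-butylsilanediyl)-2-O-(triethylsilyl)-D-arabinofuranose
Product: 6 methyl (Z)-2,3-dideoxy-5,7-O-(di-tert-butylsilanediyl)-2-iodo-4-O-(triethylsilyl)-D-arabino-hept-2-enonate (free 6-OH), via open-chain hydroxy aldehyde 5 (not isolated)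
Conditions: Ph3P=CHCO2Me, N-iodosuccinimide, CH2Cl2, −20 °C → rt; then 4, PhCO2H (cat.), 40 °C
Reagents that add atoms: methyl (triphenylphosphoranylidene)acetate `COC(=O)C=P(c1ccccc1)(c1ccccc1)c1ccccc1`; N-iodosuccinimide `O=C1CCC(=O)N1I`
Why: Wittig olefination of the aldehyde tautomer 5 with the stabilised α-iodo ylide made in the flask; such α-halo ylides place the halogen cis to the chain, which should give the (Z)-2-iodoenoate needed for ring closure, and the ring opening frees the former furanose oxygen alone.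

Step 5
Reactants: 6 methyl (Z)-2,3-dideoxy-5,7-O-(di-tert-butylsilanediyl)-2-iodo-4-O-(triethylsilyl)-D-arabino-hept-2-enonate
Product: 7 (Z)-2,3-dideoxy-5,7-O-(di-tert-butylsilanediyl)-2-iodo-4-O-(triethylsilyl)-D-arabino-hept-2-enitol (free 1-OH and 6-OH)
Conditions: iBu2AlH (4 equiv), CH2Cl2, −78 → −40 °C; Rochelle salt work-up
Reagents that add atoms: none
Why: iBu2AlH 1,2-reduction of the conjugated ester to the primary allylic alcohol (the future C7 carbinol); the alkenyl iodide, its geometry and the silyl groups should be untouched at low temperature.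

Step 6
Reactants: 7 (Z)-2,3-dideoxy-5,7-O-(di-tert-butylsilanediyl)-2-iodo-4-O-(triethylsilyl)-D-arabino-hept-2-enitol
Product: 8 (Z)-1,6-di-O-benzoyl-2,3-dideoxy-5,7-O-(di-tert-butylsilanediyl)-2-iodo-4-O-(triethylsilyl)-D-arabino-hept-2-enitol
Conditions: BzCl (3 equiv), pyridine, DMAP (cat.), CH2Cl2, 0 °C → rt
Reagents that add atoms: benzoyl chloride `O=C(Cl)c1ccccc1`
Why: DMAP-catalysed acylation of the only two free hydroxyls installs both benzoates of the target at once, on the primary allylic oxygen (future C7–O) and on the former ring oxygen (future C5–O).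

Step 7
Reactants: 8 (Z)-1,6-di-O-benzoyl-2,3-dideoxy-5,7-O-(di-tert-butylsilanediyl)-2-iodo-4-O-(triethylsilyl)-D-arabino-hept-2-enitol
Product: 9 (Z)-1,6-di-O-benzoyl-2,3-dideoxy-5,7-O-(di-tert-butylsilanediyl)-2-iodo-D-arabino-hept-2-enitol (free 4-OH)
Conditions: PPTS (0.2 equiv), MeOH/CH2Cl2 1:1, 0 °C → rt
Reagents that add atoms: none
Why: Acid-catalysed methanolysis should cleave the triethylsilyl ether much faster than the hindered cyclic di-tert-butylsilylene, and the freed hydroxyl has no vicinal ester, so no acyl shift is expected.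

Step 8
Reactants: 9 (Z)-1,6-di-O-benzoyl-2,3-dideoxy-5,7-O-(di-tert-butylsilanediyl)-2-iodo-D-arabino-hept-2-enitol
Product: 10 (Z)-4-O-acetyl-1,6-di-O-benzoyl-2,3-dideoxy-5,7-O-(di-tert-butylsilanediyl)-2-iodo-D-arabino-hept-2-enitol
Conditions: Ac2O, pyridine, DMAP (cat.), CH2Cl2, 0 °C
Reagents that add atoms: acetic anhydride `CC(=O)OC(C)=O`
Why: Acetylation of the single free (allylic) hydroxyl gives the C1 acetate of the target with retention, since the C–O bond is not touched.

Step 9
Reactants: 10 (Z)-4-O-acetyl-1,6-di-O-benzoyl-2,3-dideoxy-5,7-O-(di-tert-butylsilanediyl)-2-iodo-D-arabino-hept-2-enitol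
Product: 11 (Z)-4-O-acetyl-1,6-di-O-benzoyl-2,3-dideoxy-5-O-(di-tert-butylfluorosilyl)-2-iodo-D-arabino-hept-2-enitol (free 7-OH)
Conditions: BF3·SMe2 (3 equiv), CH2Cl2, 0 °C; pH 7 buffer quench, crude product used directly
Reagents that add atoms: boron trifluoride–dimethyl sulfide complex `C[S+](C)[B-](F)(F)F`
Why: Lewis-acid-mediated regioselective monodeprotection of a di-tert-butylsilylene: BF3 should open the Si–O bond at the less hindered primary oxygen and deliver fluoride to silicon, leaving the secondary oxygen (future C6–O) as a bulky fluorosilyl ether.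

Step 10
Reactants: 11 (Z)-4-O-acetyl-1,6-di-O-benzoyl-2,3-dideoxy-5-O-(di-tert-butylfluorosilyl)-2-iodo-D-arabino-hept-2-enitol
Product: 12 (Z)-4-O-acetyl-2,7-di-O-benzoyl-5,6-dideoxy-3-O-(di-tert-butylfluorosilyl)-6-iodo-aldehydo-D-lyxo-hept-5-enose
Conditions: Dess–Martin periodinane, CH2Cl2, 0 °C → rt; used crude at once
Reagents that add atoms: none
Why: Dess–Martin oxidation of the primary alcohol under near-neutral conditions, which should avoid epimerisation of the α-benzoyloxy centre and β-elimination.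

Step 11
Reactants: 12 (Z)-4-O-acetyl-2,7-di-O-benzoyl-5,6-dideoxy-3-O-(di-tert-butylfluorosilyl)-6-iodo-aldehydo-D-lyxo-hept-5-enose
Product: 14 (1R,4S,5R,6S)-1-O-acetyl-5-O-benzoyl-3-[(benzoyloxy)methyl]-6-O-(di-tert-butylfluorosilyl)cyclohex-2-ene-1,4,5,6-tetrol, via alkenylchromium dichloride 13 (not isolated)
Conditions: CrCl2 (8 equiv), NiCl2 (2 mol %), degassed DMSO, 0.005 M, rt; aq. NH4Cl work-up
Reagents that add atoms: none
Why: Zerovalent nickel (formed from NiCl2 by CrCl2) inserts into the C3–I bond with retention of the Z geometry, transmetalation to trivalent chromium gives alkenylchromium dichloride 13, and its C3–Cr bond adds to the chromium-bound C4 aldehyde; the chromium alkoxide is hydrolysed on work-up (intramolecular Nozaki–Hiyama–Kishi reaction). The closest known reaction type is the Ni/Cr-mediated closure of carbohydrate-derived (Z)-2-haloalkenyl aldehydes to polyoxygenated cyclohex-2-enols. The cyclohexene closes in the 6-exo-trig mode at the carbonyl, and because the C1 chain is cis to chromium the C2=C3 double bond ends inside the ring unchanged. The only new stereocentre, C4, is set by the substrate: in the chair-like closure the bulky O6 fluorosilyl ether and the trans O1 acetate should sit equatorial, which makes the C5 benzoate axial, and the aldehyde C=O then lies anti to that C5–O bond (dipole-opposed Cornforth-type arrangement, free of A(1,2) strain with the C7 arm), so C3 should be delivered to the Si face and the C4 oxygen should end pseudoaxial and trans to the C5 benzoate. The step needs chemoselectivity for the aldehyde over three esters and no loss of the allylic C7 benzoate, which the covalent, weakly basic carbon–chromium bond should provide, and cyclisation over dimerisation, which high dilution should provide.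

Step 12
Reactants: 14 (1R,4S,5R,6S)-1-O-acetyl-5-O-benzoyl-3-[(benzoyloxy)methyl]-6-O-(di-tert-butylfluorosilyl)cyclohex-2-ene-1,4,5,6-tetrol
Product: 15 CNP0169028.1, (1R,4S,5R,6S)-1-O-acetyl-5-O-benzoyl-3-[(benzoyloxy)methyl]cyclohex-2-ene-1,4,5,6-tetrol
Conditions: HF·pyridine, pyridine, THF, 0 °C → rt
Reagents that add atoms: none
Why: Fluoride-mediated cleavage of the fluorosilyl ether under buffered, mildly acidic conditions, where acetate and benzoate shifts between neighbouring oxygens should be slow; no stereocentre is touched.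

## Compound list

```
1 | D-arabinono-1,4-lactone | O=C1[C@@H](O)[C@H](O)[C@@H](CO)O1 | starting material
2 | 3,5-O-(di-tert-butylsilanediyl)-D-arabinono-1,4-lactone | O=C1[C@@H](O)[C@@H]2O[Si](C(C)(C)C)(C(C)(C)C)OC[C@H]2O1 | intermediate
3 | 3,5-O-(di-tert-butylsilanediyl)-2-O-(triethylsilyl)-D-arabinono-1,4-lactone | O=C1[C@@H](O[Si](CC)(CC)CC)[C@@H]2O[Si](C(C)(C)C)(C(C)(C)C)OC[C@H]2O1 | intermediate
4 | 3,5-O-(di-tert-butylsilanediyl)-2-O-(triethylsilyl)-D-arabinofuranose (anomeric mixture) | OC1[C@@H](O[Si](CC)(CC)CC)[C@@H]2O[Si](C(C)(C)C)(C(C)(C)C)OC[C@H]2O1 | intermediate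
5 | 3,5-O-(di-tert-butylsilanediyl)-2-O-(triethylsilyl)-aldehydo-D-arabinose (open-chain tautomer of 4) | O=C[C@@H](O[Si](CC)(CC)CC)[C@@H]1O[Si](C(C)(C)C)(C(C)(C)C)OC[C@H]1O | intermediate (not isolated)
6 | methyl (Z)-2,3-dideoxy-5,7-O-(di-tert-butylsilanediyl)-2-iodo-4-O-(triethylsilyl)-D-arabino-hept-2-enonate | COC(=O)/C(I)=C/[C@@H](O[Si](CC)(CC)CC)[C@@H]1O[Si](C(C)(C)C)(C(C)(C)C)OC[C@H]1O | intermediate
7 | (Z)-2,3-dideoxy-5,7-O-(di-tert-butylsilanediyl)-2-iodo-4-O-(triethylsilyl)-D-arabino-hept-2-enitol | OC/C(I)=C/[C@@H](O[Si](CC)(CC)CC)[C@@H]1O[Si](C(C)(C)C)(C(C)(C)C)OC[C@H]1O | intermediate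
8 | (Z)-1,6-di-O-benzoyl-2,3-dideoxy-5,7-O-(di-tert-butylsilanediyl)-2-iodo-4-O-(triethylsilyl)-D-arabino-hept-2-enitol | O=C(c1ccccc1)OC/C(I)=C/[C@@H](O[Si](CC)(CC)CC)[C@@H]2O[Si](C(C)(C)C)(C(C)(C)C)OC[C@H]2OC(=O)c3ccccc3 | intermediate
9 | (Z)-1,6-di-O-benzoyl-2,3-dideoxy-5,7-O-(di-tert-butylsilanediyl)-2-iodo-D-arabino-hept-2-enitol | O=C(c1ccccc1)OC/C(I)=C/[C@@H](O)[C@@H]2O[Si](C(C)(C)C)(C(C)(C)C)OC[C@H]2OC(=O)c3ccccc3 | intermediate
10 | (Z)-4-O-acetyl-1,6-di-O-benzoyl-2,3-dideoxy-5,7-O-(di-tert-butylsilanediyl)-2-iodo-D-arabino-hept-2-enitol | O=C(c1ccccc1)OC/C(I)=C/[C@@H](OC(C)=O)[C@@H]2O[Si](C(C)(C)C)(C(C)(C)C)OC[C@H]2OC(=O)c3ccccc3 | intermediate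
11 | (Z)-4-O-acetyl-1,6-di-O-benzoyl-2,3-dideoxy-5-O-(di-tert-butylfluorosilyl)-2-iodo-D-arabino-hept-2-enitol | O=C(c1ccccc1)OC/C(I)=C/[C@@H](OC(C)=O)[C@H](O[Si](F)(C(C)(C)C)C(C)(C)C)[C@H](OC(=O)c2ccccc2)CO | intermediate
12 | (Z)-4-O-acetyl-2,7-di-O-benzoyl-5,6-dideoxy-3-O-(di-tert-butylfluorosilyl)-6-iodo-aldehydo-D-lyxo-hept-5-enose | O=C(c1ccccc1)OC/C(I)=C/[C@@H](OC(C)=O)[C@H](O[Si](F)(C(C)(C)C)C(C)(C)C)[C@H](OC(=O)c2ccccc2)C=O | intermediate
13 | alkenylchromium dichloride of 12 (CrCl2 in place of iodine, Z geometry kept) | O=C(c1ccccc1)OC/C([Cr](Cl)Cl)=C/[C@@H](OC(C)=O)[C@H](O[Si](F)(C(C)(C)C)C(C)(C)C)[C@H](OC(=O)c2ccccc2)C=O | intermediate (not isolated)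
14 | (1R,4S,5R,6S)-1-O-acetyl-5-O-benzoyl-3-[(benzoyloxy)methyl]-6-O-(di-tert-butylfluorosilyl)cyclohex-2-ene-1,4,5,6-tetrol | O=C(c1ccccc1)OCC2=C[C@@H](OC(C)=O)[C@H](O[Si](F)(C(C)(C)C)C(C)(C)C)[C@H](OC(=O)c3ccccc3)[C@H]2O | intermediate
15 | CNP0169028.1, (1R,4S,5R,6S)-1-O-acetyl-5-O-benzoyl-3-[(benzoyloxy)methyl]cyclohex-2-ene-1,4,5,6-tetrol | CC(=O)O[C@@H]1C=C(COC(=O)c2ccccc2)[C@H](O)[C@@H](OC(=O)c2ccccc2)[C@H]1O | target
```

Total step count: 12. Longest linear sequence: 12 steps (1 → 15, fully linear).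

## Steps most likely to fail

1. Step 11 (key step). What may go wrong: the alkenylchromium adds to the wrong face of the aldehyde, or without useful preference, so that the C4 oxygen does not end trans to the C5 benzoate. Fallback (stereo-correction by oxidation and directed reduction instead of stereocontrol in the closure): the crude cyclisation product 14, whatever its composition at C4, is oxidised with Dess–Martin periodinane in CH2Cl2 to the single cyclohex-2-en-4-one F1. HF·pyridine then removes the fluorosilyl group to give the 6-hydroxy enone F2. Me4NBH(OAc)3 in MeCN/AcOH at −20 °C (hydroxyl-directed Evans–Saksena reduction) should deliver hydride from the face of the C6 hydroxyl, placing the C4 hydroxyl anti to it, and returns to the route at target 15.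

2. Step 4. What may go wrong: slow opening of the bicyclic lactol, re-addition of the freed hydroxyl to the iodoacrylate (oxa-Michael closure to a C-glycoside), and erosion of the Z geometry. Fallback (alkyne route, with the iodine introduced by trans-hydrometalation): from lactol 4, the Ohira–Bestmann reagent (K2CO3, MeOH, rt) gives the terminal alkyne F3. Its dianion (n-BuLi, THF, −78 °C) is trapped with paraformaldehyde to give the propargylic alcohol F4. Ruthenium-catalysed trans-hydrostannation ([Cp*RuCl]4 cat., Bu3SnH, CH2Cl2), directed to the proximal carbon by the free propargylic hydroxyl, gives the (Z)-alkenylstannane F5. Iododestannylation (I2, CH2Cl2, 0 °C) with retention rejoins the route at diol 7.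

3. Step 9. What may go wrong: opening of the silylene at the secondary instead of the primary oxygen, ionisation of the allylic esters by the Lewis acid, or a 1,2-shift of the benzoyl group to the liberated primary hydroxyl. Fallback (no protection of the C6 oxygen; the primary carbinol is singled out by oxidation, not by silicon): from 10, HF·pyridine (pyridine, THF) removes the silylene completely to give the diol F6. TEMPO (cat.)/PhI(OAc)2 in CH2Cl2 oxidises only the primary hydroxyl to the hydroxy aldehyde F7. The CrCl2/NiCl2 closure of step 11 applied to F7 then gives target 15 directly.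

## Further compounds

```
F1 | step 11 | 4-oxo analogue of 14: 1-O-acetyl-5-O-benzoyl-3-[(benzoyloxy)methyl]-6-O-(di-tert-butylfluorosilyl)-1,5,6-trihydroxycyclohex-2-en-4-one (C1, C5, C6 as in 14) | O=C(c1ccccc1)OCC2=C[C@@H](OC(C)=O)[C@H](O[Si](F)(C(C)(C)C)C(C)(C)C)[C@H](OC(=O)c3ccccc3)C2=O
F2 | step 11 | 4-oxo analogue of 15: 1-O-acetyl-5-O-benzoyl-3-[(benzoyloxy)methyl]-1,5,6-trihydroxycyclohex-2-en-4-one (free 6-OH; C1, C5, C6 as in 15) | O=C(c1ccccc1)OCC2=C[C@@H](OC(C)=O)[C@H](O)[C@H](OC(=O)c3ccccc3)C2=O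
F3 | step 4 | 1,2-dideoxy-4,6-O-(di-tert-butylsilanediyl)-3-O-(triethylsilyl)-D-arabino-hex-1-ynitol | C#C[C@@H](O[Si](CC)(CC)CC)[C@@H]1O[Si](C(C)(C)C)(C(C)(C)C)OC[C@H]1O
F4 | step 4 | 2,3-dideoxy-5,7-O-(di-tert-butylsilanediyl)-4-O-(triethylsilyl)-D-arabino-hept-2-ynitol | OCC#C[C@@H](O[Si](CC)(CC)CC)[C@@H]1O[Si](C(C)(C)C)(C(C)(C)C)OC[C@H]1O
F5 | step 4 | (Z)-2,3-dideoxy-5,7-O-(di-tert-butylsilanediyl)-2-(tributylstannyl)-4-O-(triethylsilyl)-D-arabino-hept-2-enitol | OC/C([Sn](CCCC)(CCCC)CCCC)=C/[C@@H](O[Si](CC)(CC)CC)[C@@H]1O[Si](C(C)(C)C)(C(C)(C)C)OC[C@H]1O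
F6 | step 9 | (Z)-4-O-acetyl-1,6-di-O-benzoyl-2,3-dideoxy-2-iodo-D-arabino-hept-2-enitol (free 5-OH and 7-OH) | O=C(c1ccccc1)OC/C(I)=C/[C@@H](OC(C)=O)[C@H](O)[C@H](OC(=O)c2ccccc2)CO
F7 | step 9 | (Z)-4-O-acetyl-2,7-di-O-benzoyl-5,6-dideoxy-6-iodo-aldehydo-D-lyxo-hept-5-enose (free 3-OH) | O=C(c1ccccc1)OC/C(I)=C/[C@@H](OC(C)=O)[C@H](O)[C@H](OC(=O)c2ccccc2)C=O
```
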